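**Retrosynthetic overview**

- The strategy rests on the furan C2=C3 bond, the enol-ether double bond between C2 (bonded to O1 and the aryl ring) and C3 (bearing the methoxy group). It is cut to an aryl ester carbonyl (C2, with O1 as the ester oxygen) and an α-methoxybenzylic phosphonium ylide (C3), so the 3-methoxy group arrives on the ylide carbon.
- The phosphonium salt comes from the dimethyl acetal of an ortho-aroyloxybenzaldehyde by exchange with PPh3·HBr. The ester comes from 4-(allyloxy)-2-hydroxy-5-prenylbenzaldehyde and 2-(allyloxy)-4-methoxybenzoyl chloride.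
- The prenyl group is placed on C5 of 2,4-dihydroxybenzaldehyde by iodination and Stille coupling with a prenylstannane made from prenyl bromide, before any allyl ether is present.
- Ring order: both benzene rings are bought; the furan ring is the only ring formed (step 10). The two allyl ethers are removed last with zerovalent palladium.

Key step: step 10

Remark on the chemistry: the target has no stereocentre; the benzylic carbon of the phosphonium salt is the only stereocentre on the route, is formed racemic and disappears in the key step. "Prenyl" means 3-methylbut-2-en-1-yl and "allyl" means prop-2-en-1-yl throughout.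

**Route**

Step 1
Reactants: 1 2,4-dihydroxybenzaldehyde
Product: 2 2,4-dihydroxy-5-iodobenzaldehyde
Conditions: ICl, AcOH, rt
Reagents that add atoms: iodine monochloride, ClI
Why: Electrophilic aromatic iodination should go to C5, which is para to the 2-hydroxyl and ortho to the 4-hydroxyl and less crowded than C3 between the two hydroxyls.

Step 2
Reactants: 3 prenyl bromide
Product: 5 tributyl(3-methylbut-2-en-1-yl)stannane, via prenylmagnesium bromide 4 (not isolated)
Conditions: Mg turnings, Bu3SnCl, THF, 0 °C → rt (Barbier conditions)
Reagents that add atoms: tributyltin chloride, CCCC[Sn](Cl)(CCCC)CCCC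
Why: In this Barbier reaction Mg inserts into the allylic C–Br bond and the allylic Grignard reagent is trapped at once by the bulky tin chloride at its unhindered primary carbon, which should give the primary prenyl stannane and keep Wurtz coupling low.

Step 3
Reactants: 2 2,4-dihydroxy-5-iodobenzaldehyde; 5 tributyl(3-methylbut-2-en-1-yl)stannane
Product: 6 2,4-dihydroxy-5-prenylbenzaldehyde
Conditions: Pd(PPh3)4 (5 mol %), DMF, 90 °C
Reagents that add atoms: none
Why: Stille coupling (oxidative addition of the aryl iodide to zerovalent palladium, transmetalation of the allylic stannane, reductive elimination at the less hindered allyl terminus) should give the linear prenyl arene and tolerates free phenols and the aldehyde.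

Step 4
Reactants: 6 2,4-dihydroxy-5-prenylbenzaldehyde
Product: 7 4-(allyloxy)-2-hydroxy-5-prenylbenzaldehyde
Conditions: allyl bromide (1.05 equiv), CsHCO3, MeCN, 60 °C
Reagents that add atoms: allyl bromide, C=CCBr
Why: Williamson etherification with a weak base should alkylate only the 4-hydroxyl, which is the more acidic one (para to the formyl group), while the 2-hydroxyl is held in a hydrogen bond to the aldehyde.

Step 5
Reactants: 8 2-hydroxy-4-methoxybenzoic acid
Product: 10 2-(allyloxy)-4-methoxybenzoic acid, via allyl 2-(allyloxy)-4-methoxybenzoate 9 (not isolated)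
Conditions: allyl bromide (2.5 equiv), K2CO3, DMF, 60 °C; then NaOH, MeOH/H2O, 60 °C; HCl (aq) work-up
Reagents that add atoms: allyl bromide, C=CCBr; sodium hydroxide, [Na+].[OH-]
Why: Double O-alkylation of the phenol and the carboxylate followed by saponification of the allyl ester (acyl–oxygen cleavage, the aryl allyl ether being stable to hydroxide) should leave only the phenol protected.

Step 6
Reactants: 10 2-(allyloxy)-4-methoxybenzoic acid
Product: 11 2-(allyloxy)-4-methoxybenzoyl chloride
Conditions: (COCl)2, DMF (cat.), CH2Cl2, 0 °C → rt; concentrated and used crude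
Reagents that add atoms: oxalyl chloride, ClC(=O)C(=O)Cl
Why: Acid chloride formation through the Vilsmeier-type chloroiminium species is neutral enough to leave the allyl ether and the methyl ether untouched.

Step 7
Reactants: 7 4-(allyloxy)-2-hydroxy-5-prenylbenzaldehyde; 11 2-(allyloxy)-4-methoxybenzoyl chloride
Product: 12 5-(allyloxy)-2-formyl-4-prenylphenyl 2-(allyloxy)-4-methoxybenzoate
Conditions: Et3N, DMAP (cat.), CH2Cl2, 0 °C → rt
Reagents that add atoms: none
Why: Acylation of the phenol under nucleophilic catalysis by DMAP should give the aryl ester, the only free hydroxyl being the one ortho to the aldehyde.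

Step 8
Reactants: 12 5-(allyloxy)-2-formyl-4-prenylphenyl 2-(allyloxy)-4-methoxybenzoate
Product: 13 5-(allyloxy)-2-(dimethoxymethyl)-4-prenylphenyl 2-(allyloxy)-4-methoxybenzoate
Conditions: HC(OMe)3, p-TsOH·H2O (2 mol %), MeOH/CH2Cl2, rt; Et3N quench; used without chromatography on acidic silica
Reagents that add atoms: trimethyl orthoformate, COC(OC)OC; methanol, CO
Why: Acid-catalysed acetalisation is driven by the orthoformate as water scavenger, and the crowded, electron-rich aroyl ester should resist methanolysis under these weakly acidic conditions at room temperature.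

Step 9
Reactants: 13 5-(allyloxy)-2-(dimethoxymethyl)-4-prenylphenyl 2-(allyloxy)-4-methoxybenzoate
Product: 14 racemic {[4-(allyloxy)-2-{[2-(allyloxy)-4-methoxybenzoyl]oxy}-5-prenylphenyl](methoxy)methyl}triphenylphosphonium bromide
Conditions: PPh3·HBr (1.05 equiv), CH2Cl2, 4 Å molecular sieves, rt; precipitation with Et2O
Reagents that add atoms: triphenylphosphine hydrobromide, [Br-].c1ccc(cc1)[PH+](c1ccccc1)c1ccccc1
Why: In this acetal-to-α-alkoxyphosphonium exchange the acid ionises the acetal to an oxocarbenium ion stabilised by the para allyloxy group, triphenylphosphine captures it at carbon, and the new benzylic stereocentre is formed racemic without consequence.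

Step 10
Reactants: 14 racemic {[4-(allyloxy)-2-{[2-(allyloxy)-4-methoxybenzoyl]oxy}-5-prenylphenyl](methoxy)methyl}triphenylphosphonium bromide
Product: 16 6-(allyloxy)-2-[2-(allyloxy)-4-methoxyphenyl]-3-methoxy-5-prenylbenzofuran, via phosphonium ylide 15 (not isolated)
Conditions: KN(SiMe3)2 (1.05 equiv), THF (0.01 M), −78 °C → rt, then 50 °C if needed
Reagents that add atoms: none
Why: Deprotonation gives the α-methoxy ylide 15, stabilised by phosphorus and the aryl ring, whose carbanion carbon (future C3) adds to the ortho aryl ester carbonyl (future C2) in a 5-exo-trig closure; the oxaphosphetane fused to the new five-membered ring then collapses with loss of triphenylphosphine oxide to the C2=C3 enol-ether bond and so completes the aromatic furan. The closest known reaction type is the intramolecular Wittig olefination of ester carbonyls used to make benzofurans from ortho-acyloxybenzyl phosphonium salts; an ester reacts here because the carbonyl is held next to the ylide and the product is aromatic. No stereocentre is formed, and the racemic centre of 14 is erased. The step needs olefination to win over loss of the aroyl group: a shift of the aroyl group from oxygen to the ylide carbon would give a phosphonium carbon without an acidic hydrogen, which cannot be drained off as a stabilised keto-ylide, and the phenoxide set free can re-add to the ketone and return to the same betaine, so both paths should lead to 16. The hindered amide base deprotonates the salt faster than it attacks the crowded ester, and high dilution suppresses intermolecular acyl transfer.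

Step 11
Reactants: 16 6-(allyloxy)-2-[2-(allyloxy)-4-methoxyphenyl]-3-methoxy-5-prenylbenzofuran
Product: 17 2-(2-hydroxy-4-methoxyphenyl)-3-methoxy-5-prenylbenzofuran-6-ol
Conditions: Pd(PPh3)4 (5 mol %), morpholine (10 equiv), THF, rt
Reagents that add atoms: none
Why: In this Tsuji–Trost deallylation zerovalent palladium ionises each aryl allyl ether to a π-allyl complex that morpholine captures, while the prenyl group (no leaving group at its allylic carbon), the methyl ethers and the furan enol ether should stay untouched.

**Compound list**

1 | 2,4-dihydroxybenzaldehyde | O=Cc1ccc(O)cc1O | starting material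
2 | 2,4-dihydroxy-5-iodobenzaldehyde | O=Cc1cc(I)c(O)cc1O | intermediate
3 | prenyl bromide (1-bromo-3-methylbut-2-ene) | CC(C)=CCBr | starting material
4 | prenylmagnesium bromide | CC(C)=CC[Mg]Br | intermediate
5 | tributyl(3-methylbut-2-en-1-yl)stannane | CCCC[Sn](CCCC)(CCCC)CC=C(C)C | intermediate
6 | 2,4-dihydroxy-5-prenylbenzaldehyde | O=Cc1cc(CC=C(C)C)c(O)cc1O | intermediate
7 | 4-(allyloxy)-2-hydroxy-5-prenylbenzaldehyde | O=Cc1cc(CC=C(C)C)c(OCC=C)cc1O | intermediate
8 | 2-hydroxy-4-methoxybenzoic acid | COc1ccc(C(=O)O)c(O)c1 | starting material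
9 | allyl 2-(allyloxy)-4-methoxybenzoate | COc1ccc(C(=O)OCC=C)c(OCC=C)c1 | intermediate
10 | 2-(allyloxy)-4-methoxybenzoic acid | COc1ccc(C(=O)O)c(OCC=C)c1 | intermediate
11 | 2-(allyloxy)-4-methoxybenzoyl chloride | COc1ccc(C(=O)Cl)c(OCC=C)c1 | intermediate
12 | 5-(allyloxy)-2-formyl-4-prenylphenyl 2-(allyloxy)-4-methoxybenzoate | O=Cc1cc(CC=C(C)C)c(OCC=C)cc1OC(=O)c1ccc(OC)cc1OCC=C | intermediate
13 | 5-(allyloxy)-2-(dimethoxymethyl)-4-prenylphenyl 2-(allyloxy)-4-methoxybenzoate | COC(OC)c1cc(CC=C(C)C)c(OCC=C)cc1OC(=O)c1ccc(OC)cc1OCC=C | intermediate
14 | racemic {[4-(allyloxy)-2-{[2-(allyloxy)-4-methoxybenzoyl]oxy}-5-prenylphenyl](methoxy)methyl}triphenylphosphonium bromide | C=CCOc1cc(OC(=O)c2ccc(OC)cc2OCC=C)c(C(OC)[P+](c2ccccc2)(c2ccccc2)c2ccccc2)cc1CC=C(C)C.[Br-] | intermediate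
15 | [4-(allyloxy)-2-{[2-(allyloxy)-4-methoxybenzoyl]oxy}-5-prenylphenyl](methoxy)methylidene(triphenyl)phosphorane (ylide) | C=CCOc1cc(OC(=O)c2ccc(OC)cc2OCC=C)c(C(OC)=P(c2ccccc2)(c2ccccc2)c2ccccc2)cc1CC=C(C)C | intermediate
16 | 6-(allyloxy)-2-[2-(allyloxy)-4-methoxyphenyl]-3-methoxy-5-prenylbenzofuran | C=CCOc1cc2oc(-c3ccc(OC)cc3OCC=C)c(OC)c2cc1CC=C(C)C | intermediate
17 | 2-(2-hydroxy-4-methoxyphenyl)-3-methoxy-5-prenylbenzofuran-6-ol | COc1ccc(-c2oc3cc(O)c(CC=C(C)C)cc3c2OC)c(O)c1 | target

**Step count**

Total steps: 11. Longest linear sequence: 8 steps (steps 1, 3, 4, 7, 8, 9, 10, 11).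

**Steps most likely to fail**

1. Step 10 (ester Wittig ring closure). The crowded, fully substituted oxaphosphetane may form too slowly, so that cleavage of the aryl ester by the base or intermolecular transfer of the aroyl group consumes the ylide. The fallback sets out from acetal 13 and comes back at benzofuran 16. It forms the C2–C3 bond by a deliberate acyl shift and closes the ring at O1–C2 by dehydration.
   - Exchange of one acetal methoxy group with benzenesulfinic acid (CaCl2, CH2Cl2, rt) would give racemic 5-(allyloxy)-2-[methoxy(phenylsulfonyl)methyl]-4-prenylphenyl 2-(allyloxy)-4-methoxybenzoate F1.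
   - LiN(SiMe3)2 (THF, −78 °C → 0 °C) would form the sulfonyl carbanion, which takes over the neighbouring aroyl group by a 1,4 shift from oxygen to carbon and should give, after protonation, racemic 2-[4-(allyloxy)-2-hydroxy-5-prenylphenyl]-1-[2-(allyloxy)-4-methoxyphenyl]-2-methoxy-2-(phenylsulfonyl)ethan-1-one F2.
   - Reductive desulfonylation (Zn, AcOH, THF, rt) would give racemic 2-[4-(allyloxy)-2-hydroxy-5-prenylphenyl]-1-[2-(allyloxy)-4-methoxyphenyl]-2-methoxyethan-1-one F3.
   - Pyridinium p-toluenesulfonate in toluene at 80 °C would close the hemiketal and dehydrate it to 16. The free phenol of F3 is para to the prenyl group, so no chroman can form.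

2. Step 3 (Stille prenylation). The unsymmetrical allyl group may be transferred through its tertiary terminus (reverse prenylation), or the double bond may migrate at 90 °C. The fallback sets out from iodide 2 and comes back at 6.
   - Stille coupling with the symmetrical allyl donor Bu3SnCH2CH=CH2 (Pd(PPh3)4, DMF, 90 °C) would give 5-allyl-2,4-dihydroxybenzaldehyde F4, for which no regiochemical question arises.
   - Cross-metathesis with 2-methyl-2-butene (second-generation Grubbs catalyst, CH2Cl2, 40 °C) would then build the trisubstituted alkene of 6.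

3. Step 9 (phosphonium salt formation). HBr may add across the trisubstituted double bond of the prenyl group, or the exchange may stall because the methanol released reverses it. The fallback sets out from acetal 13 and comes back at 14, with no Brønsted acid and no free methanol.
   - Me3SiBr (1.05 equiv) with 2,6-di-tert-butylpyridine in CH2Cl2 at −40 °C would convert the acetal into racemic 5-(allyloxy)-2-[bromo(methoxy)methyl]-4-prenylphenyl 2-(allyloxy)-4-methoxybenzoate F5.
   - PPh3 added to the same flask would displace bromide to give 14.

**Further compounds**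

F1 | step 10 | racemic 5-(allyloxy)-2-[methoxy(phenylsulfonyl)methyl]-4-prenylphenyl 2-(allyloxy)-4-methoxybenzoate | COC(c1cc(CC=C(C)C)c(OCC=C)cc1OC(=O)c1ccc(OC)cc1OCC=C)S(=O)(=O)c1ccccc1
F2 | step 10 | racemic 2-[4-(allyloxy)-2-hydroxy-5-prenylphenyl]-1-[2-(allyloxy)-4-methoxyphenyl]-2-methoxy-2-(phenylsulfonyl)ethan-1-one | COC(c1cc(CC=C(C)C)c(OCC=C)cc1O)(C(=O)c1ccc(OC)cc1OCC=C)S(=O)(=O)c1ccccc1
F3 | step 10 | racemic 2-[4-(allyloxy)-2-hydroxy-5-prenylphenyl]-1-[2-(allyloxy)-4-methoxyphenyl]-2-methoxyethan-1-one | COC(c1cc(CC=C(C)C)c(OCC=C)cc1O)C(=O)c1ccc(OC)cc1OCC=C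
F4 | step 3 | 5-allyl-2,4-dihydroxybenzaldehyde | O=Cc1cc(CC=C)c(O)cc1O
F5 | step 9 | racemic 5-(allyloxy)-2-[bromo(methoxy)methyl]-4-prenylphenyl 2-(allyloxy)-4-methoxybenzoate | COC(Br)c1cc(CC=C(C)C)c(OCC=C)cc1OC(=O)c1ccc(OC)cc1OCC=C
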